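Atom labels used throughout: ring C1 (CH bearing isopropenyl), C2=C3 (C3 bears CH3), C4 (CH bearing the CH2O arm), C5 (quaternary: CH3 and the acid arm), C6 (CH2). Side-chain carbons: C7 is the CH2O carbon on C4, C10 and C9 are the chain methylenes (C10 on C5), C8 is the carboxyl carbon.

## Analysis of the target

The target is 3-[(1R,2R,5S)-1,3-dimethyl-2-{[(2-oxo-2H-chromen-7-yl)oxy]methyl}-5-(prop-1-en-2-yl)cyclohex-3-en-1-yl]propanoic acid: one cyclohexene ring carrying four substituents, tied through a CH2–O bond to a coumarin. There are three stereocentres, C1 (S), C4 (R) and C5 (R) in the labels above. C4–H and C5–CH3 lie on one face of the ring; the C7 arm, the C10 arm and the isopropenyl group all lie on the other. C4 and C5 are adjacent and C5 is quaternary, whereas C1 is remote (1,3 to C5, 1,4 to C4) and has no heteroatom nearby to steer its formation. The sensitive parts are the coumarin (a Michael acceptor and a base-labile lactone), the skipped diene with its doubly allylic C1–H, and C4, which becomes epimerisable whenever C3 or C7 is a carbonyl. The difficulty is to set the quaternary C5 next to C4 in the absolute sense and then to place C1 without a neighbouring control element, while keeping the coumarin out of all organometallic steps. The strategy rests on one observation: C5, its CH3, C4, C7, C8, C9 and C10 are the seven carbons of a 4-methylcyclohexa-2,5-dienone if C7 is joined to C8, with C8 as the carbonyl. In that symmetrical ring C5 is prochiral, and ring C1–C6 arises when C3, as a tethered aldehyde carbon, is joined to C4, an enone β carbon.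

## Retrosynthetic reasoning

**Acid and aryl ether last (34 ⇐ 32 ⇐ 30 + 31).** The C7–O(aryl) bond is cut first. The coumarin of 31 would not survive enolate, organocopper or organorhodium chemistry, so it enters after the last of these, by a Mitsunobu reaction at the non-stereogenic primary carbon C7. The acid is carried as methyl ester 32, because a free acid would compete with the phenol as the nucleophile.

**C3–CH3 (30 ⇐ 29 ⇐ 28).** The methyl group on C3 is cut back to alkenyl triflate 28. A triflate made from the C2 enolate of a C3 ketone puts the ring alkene exactly at C2=C3, and the coupling that replaces it cannot move the alkene. The silyl ether on C7 is removed only after this step.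

**C1–isopropenyl (28 ⇐ 26 ⇐ 24 + 25).** With a carbonyl at C3, C1 is the β carbon of enone 24, so the isopropenyl group is cut off as a 1,4-donor, 25. In 24 each face of C1 is flanked by one C5 substituent in the syn-axial position (CH3 on one side, the C10 arm on the other), and the C7 arm is too far away to decide. Substrate control, as in a cuprate addition with enolate trapping, therefore cannot be relied on to place the isopropenyl group trans to the C5 methyl. The addition is planned under the control of a chiral bisphosphine on rhodium, and the triflate is made in a separate kinetic enolisation. Enone 24 comes from ketone 21 by dehydrogenation, which can only run toward C2–C1 because C5 has no hydrogen.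

**C7–C8 reconnected (21 ⇐ 20 ⇐ 19 ⇐ 17 ⇐ 16 ⇐ 14 ⇐ 13).** The two arms on C4 and C5 are read as the ends of a cut ring. Joining C7 (as carbinol) to C8 (as carbonyl) gives α-ketol 17, whose oxidative cleavage gives an aldehyde on C4 and a methyl ester on the chain. The ketol comes from the enone of 14: its γ carbon is the quaternary C5, so the only enolisable position is C7 and the oxygen goes there and nowhere else. The C9=C10 alkene of the enone is hydrogenated to the two chain methylenes. The C3 carbonyl has to be masked as the ketal of 14 during this work, since it would otherwise be the more acidic site.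

**C3–C4, the key cut (13 ⇐ 12).** Cutting C3–C4 in 13 opens ring A and leaves an aldehyde (C3) on a three-carbon tether from C5 of an achiral 4-methylcyclohexadienone, 12. The forward reaction needs C3 to act as an acyl anion, which a carbene catalyst provides. It also needs a choice between two enantiotopic enone arms, which creates C4 and C5 together. The cis relation of C4–H and C5–CH3 follows from the tether length.

**Dienone precursor (12 ⇐ 10 ⇐ 9 ⇐ 6 + 7; 6 ⇐ 2 + 3; 2 ⇐ 1).** The aldehyde of 12 is cut back to the terminal alkene of 10. The dienone comes from enone 9 by dehydrogenation, and 9 from a Robinson annulation of the α-branched aldehyde 6 with 7. Aldehyde 6 is the α-alkylation product of 1 with 3 through imine 2. A pentenyl chain is used instead of an allyl chain because a 4-allyl dienone could aromatise by a [3,3] shift.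

## Alternatives that were turned down

**Alternative 1:** The bond from C5 to C10 is cut, and C10 is taken from the CH2 of the isopropenyl group on C1. In the forward step a primary radical, made from a bromohydrin arm on C1, adds 5-exo to the β carbon C5 of a β-methyl enone (C3 carbonyl, C4 carrying the silyloxymethyl group). This gives 2-{[tert-butyl(dimethyl)silyl]oxymethyl}-6-hydroxy-1,6-dimethylbicyclo[3.2.1]octan-3-one A1. In its favour, the bridge fixes the cis relation of the C1 and C5 carbon substituents with certainty, a radical tolerates the crowding of quaternary-centre formation, and the CH2O arm on C4 can settle equatorial by equilibration, which is the required configuration. On the C1/C5 relation this plan is stronger than the chosen one, which depends on a ligand. Against it, the isopropenyl group is consumed and must be rebuilt: the carbinol bridge has to be fragmented between the carbinol carbon and C10, in competition with cleavage toward C1, and the resulting acetyl group methylenated. The chain must still be lengthened by two carbons, the C3 ketone must still be turned into C2=C3–CH3, and the substrate is a tetrasubstituted enone that itself needs several steps. The chosen route offers in exchange a catalytic entry from achiral material that sets C4 and C5 in one step and leaves every carbon of both arms in place.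

**Alternative 2:** The bonds C5–C6 and C3=C4 are cut. The chiral imine of 2-methylcyclohexan-1-one A2 adds through its secondary enamine to pent-1-en-3-one A3, and after hydrolysis an aldol condensation closes the target ring, giving (R)-1,4a-dimethyl-4,4a,5,6,7,8-hexahydronaphthalen-2(3H)-one A4. This is cheap, scalable and dependable for the quaternary centre, and it installs the C3 methyl at once; on cost and robustness of the first stereocentre it is at least as good as the chosen key step. Its weakness for this target lies in what follows. The ring to be sacrificed in A4 is four plain methylenes, so cutting between C7 and C8 needs oxidation of two adjacent unactivated carbons, of which only the one next to the alkene is activated. C4 is sp2 and must receive its hydrogen cis to the C5 methyl. The carbonyl sits on C2, so C1 must be alkenylated α to it and the oxygen then removed. In 13, by contrast, the ring to be cut already carries a carbonyl at C8 next to the only enolisable carbon C7, C4 is already set, and the C3 carbonyl serves both C1 and the C2=C3–CH3 unit.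

**Alternative 3:** The bond from C5 to C10 is cut together with a temporary bond from C10 to C6. Birch reduction of 2,6-dimethylbenzoic acid A5 and reduction of the acid give a dienylmethanol whose diazoacetate, (2,6-dimethylcyclohexa-2,5-dien-1-yl)methyl diazoacetate A6, has a mirror plane. A chiral rhodium carbenoid adds to one enantiotopic ring alkene and gives the cyclopropane-fused tricyclic δ-lactone A7. This is the shortest route to a compound with C4 and C5 set; the C3 methyl, the C2=C3 alkene and the CH2O carbon at the right oxidation level are all present from the start. On speed to the core it beats the chosen route. Against it, the acyl carbon sits directly on C10, so the chain is one carbon short and must be homologated. The cyclopropane must be opened at C10–C6 and not at C10–C5. C1 is a bare allylic methylene, so the isopropenyl group would have to be introduced by allylic functionalisation with stereocontrol and without moving the alkene. Enantioselective cyclopropanation of a trisubstituted alkene with six-membered lactone closure is also a less secure class. The chosen route is longer to its core but keeps a carbonyl at C3, from which C1, C2 and C3 are all reached by standard enone chemistry.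

Key step: step 6

Assumption: one antipode of the aminoindanol-derived triazolium salt is taken to give (4aS,8aR)-13; the sense of induction is to be established on the first run.

## Route

Step 1
Reactants: 1 propanal
Product: 2 (E)-N-tert-butylpropan-1-imine
Conditions: tBuNH2, neat, 0 °C → rt; KOH pellets; distil
Reagents that add atoms: tert-butylamine, CC(C)(C)N
Why: Condensation of an unhindered aldehyde with a primary amine gives the aldimine; the bulky N-substituent suppresses self-condensation and N-alkylation in the next step.

Step 2
Reactants: 2 (E)-N-tert-butylpropan-1-imine; 3 5-bromopent-1-ene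
Product: 6 2-methylhept-6-enal (racemic), via lithium aza-enolate 4 (not isolated), via alkylated imine 5 (not isolated)
Conditions: LiN(iPr)2, THF, −78 → 0 °C; then 3, −78 °C → rt; then 1 M HCl, rt
Reagents that add atoms: water, O
Why: Metalloenamine alkylation: the aza-enolate is C-alkylated once by the primary bromide, and mild acid hydrolysis releases the α-branched aldehyde. The stereocentre is racemic and is erased when the dienone is formed in step 4.

Step 3
Reactants: 6 2-methylhept-6-enal (racemic); 7 but-3-en-2-one
Product: 9 4-methyl-4-(pent-4-en-1-yl)cyclohex-2-en-1-one (racemic), via keto aldehyde 8 (not isolated)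
Conditions: H2SO4 (cat.), toluene, 45 °C then reflux (Dean–Stark)
Reagents that add atoms: none
Why: Acid-catalysed Robinson annulation: the enol of the α-branched aldehyde adds to the enone, and the methyl ketone of 8 condenses onto the aldehyde, which has no α-hydrogen left, so only one aldol mode exists. This is the classical route to 4,4-disubstituted cyclohexenones.

Step 4
Reactants: 9 4-methyl-4-(pent-4-en-1-yl)cyclohex-2-en-1-one (racemic)
Product: 10 4-methyl-4-(pent-4-en-1-yl)cyclohexa-2,5-dien-1-one
Conditions: DDQ, dioxane, reflux
Reagents that add atoms: none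
Why: Quinone dehydrogenation of the enone through its dienol gives the cross-conjugated dienone; the quaternary carbon blocks aromatisation and the isolated terminal alkene is not activated toward hydride abstraction.

Step 5
Reactants: 10 4-methyl-4-(pent-4-en-1-yl)cyclohexa-2,5-dien-1-one
Product: 12 4-(1-methyl-4-oxocyclohexa-2,5-dien-1-yl)butanal, via diol 11 (not isolated)
Conditions: OsO4 (cat.), NaIO4, 2,6-lutidine, dioxane/H2O, rt
Reagents that add atoms: osmium tetroxide, O=[Os](=O)(=O)=O; sodium periodate, [Na+].[O-]I(=O)(=O)=O
Why: Lemieux–Johnson oxidation: the electron-rich monosubstituted alkene is dihydroxylated far faster than the electron-poor dienone alkenes, which are also shielded by the quaternary carbon, and periodate cleaves the diol as it forms. The lutidine buffer limits over-oxidation.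

Step 6
Reactants: 12 4-(1-methyl-4-oxocyclohexa-2,5-dien-1-yl)butanal
Product: 13 (4aS,8aR)-4a-methyl-3,4,4a,8a-tetrahydronaphthalene-1,7(2H,8H)-dione
Conditions: cis-2-(pentafluorophenyl)-5a,10b-dihydro-4H,6H-indeno[2,1-b][1,2,4]triazolo[4,3-d][1,4]oxazin-2-ium tetrafluoroborate (20 mol %; whichever enantiomer gives (4aS,8aR)-13), KN(SiMe3)2 (20 mol %), toluene, 23 °C
Reagents that add atoms: none
Why: Deprotonation of the triazolium salt gives the triazolylidene, which adds to the aldehyde of 12; proton transfer then gives the enaminol, an acyl anion equivalent at C3. This carbon adds to the β carbon of one enone arm (C4), and after proton transfer the carbene is expelled, leaving the 1,4-diketone 13. The closest known reaction type is the carbene-catalysed asymmetric intramolecular Stetter desymmetrisation of 4,4-disubstituted cyclohexa-2,5-dienones. Ring A closes in a 6-exo-trig mode. C4 and C5 are created in the same event: their relative configuration (cis fusion, C4–H cis to C5–CH3) is imposed by the three-carbon tether, which can reach the β carbon only on the face of C5 from which it leaves. Their absolute configuration depends on which enantiotopic arm is attacked, and that choice is made by the chiral pocket of the aminoindanol-derived carbene. The step needs enantiotopic-group selectivity and preference for the Stetter path over benzoin and aldol reactions; the second is served by the substoichiometric base, the non-polar solvent and the closeness of the aldehyde to a doubly activated acceptor. The enolate is finally protonated at C7, which is not stereogenic.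

Step 7
Reactants: 13 (4aS,8aR)-4a-methyl-3,4,4a,8a-tetrahydronaphthalene-1,7(2H,8H)-dione
Product: 14 (4a'S,8a'R)-4a'-methyl-3',4',4a',8a'-tetrahydro-2'H-spiro[1,3-dioxolane-2,1'-naphthalen]-7'(8'H)-one
Conditions: Me3SiOCH2CH2OSiMe3, Me3SiOTf (cat.), CH2Cl2, −78 → −20 °C; pyridine quench
Reagents that add atoms: 1,2-bis(trimethylsilyloxy)ethane, C[Si](C)(C)OCCO[Si](C)(C)C
Why: Chemoselective ketalisation: under silyl triflate catalysis at low temperature a saturated ketone is ketalised much faster than a conjugated enone, so only the C3 carbonyl is masked. The cold, non-aqueous conditions should leave the epimerisable C4 untouched.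

Step 8
Reactants: 14 (4a'S,8a'R)-4a'-methyl-3',4',4a',8a'-tetrahydro-2'H-spiro[1,3-dioxolane-2,1'-naphthalen]-7'(8'H)-one
Product: 16 8'-hydroxy derivative of 14 (both epimers at the carbinol carbon C7; ring fusion as in 14), via potassium dienolate 15 (not isolated)
Conditions: KN(SiMe3)2, THF, −78 °C; then 2-(phenylsulfonyl)-3-phenyloxaziridine, −78 °C; aq. NH4Cl
Reagents that add atoms: 2-(phenylsulfonyl)-3-phenyloxaziridine, O=S(=O)(c1ccccc1)N1OC1c1ccccc1
Why: Enolate hydroxylation: the enone has no γ-hydrogen because C5 is quaternary, so the base can only form the cross-conjugated dienolate at C7, and the N-sulfonyloxaziridine transfers oxygen to that carbon. The configuration of the new carbinol is irrelevant, since C7 becomes a CH2O carbon.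

Step 9
Reactants: 16 8'-hydroxy derivative of 14
Product: 17 saturated α-ketol (5',6'-dihydro derivative of 16; both epimers at C7)
Conditions: H2 (1 atm), Pd/C, EtOAc, rt
Reagents that add atoms: none
Why: Heterogeneous hydrogenation saturates the disubstituted enone alkene (the future C9 and C10 methylenes) under neutral conditions that should not isomerise the α-ketol; ketal and carbinol are inert.

Step 10
Reactants: 17 saturated α-ketol
Product: 19 methyl 3-[(6S,7S)-6-(hydroxymethyl)-7-methyl-1,4-dioxaspiro[4.5]decan-7-yl]propanoate, via aldehyde ester 18 (not isolated)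
Conditions: Pb(OAc)4, MeOH/toluene, 0 °C; then NaBH4, −20 → 0 °C
Reagents that add atoms: methanol, CO
Why: Glycol-type cleavage of the α-ketol through its methanol hemiketal cuts C7–C8 and gives the aldehyde on C4 and the methyl ester of the chain. Immediate borohydride reduction of 18 in the same pot removes the formyl group before C4 can epimerise, and the ester is not reduced at this temperature.

Step 11
Reactants: 19 methyl 3-[(6S,7S)-6-(hydroxymethyl)-7-methyl-1,4-dioxaspiro[4.5]decan-7-yl]propanoate
Product: 20 methyl 3-[(6S,7S)-6-{[tert-butyl(diphenyl)silyl]oxymethyl}-7-methyl-1,4-dioxaspiro[4.5]decan-7-yl]propanoate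
Conditions: tBuPh2SiCl, imidazole, DMF, rt
Reagents that add atoms: tert-butyl(chloro)diphenylsilane, CC(C)(C)[Si](Cl)(c1ccccc1)c1ccccc1
Why: Silylation of a primary alcohol; this silyl ether is chosen because it should survive the acid of step 12 and the enolate and organometallic steps, and it is removed by fluoride.

Step 12
Reactants: 20 methyl 3-[(6S,7S)-6-{[tert-butyl(diphenyl)silyl]oxymethyl}-7-methyl-1,4-dioxaspiro[4.5]decan-7-yl]propanoate
Product: 21 methyl 3-[(1S,2S)-2-{[tert-butyl(diphenyl)silyl]oxymethyl}-1-methyl-3-oxocyclohexyl]propanoate
Conditions: PPTS, acetone/H2O, 55 °C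
Reagents that add atoms: water, O
Why: Mild acid-catalysed hydrolysis of the dioxolane releases the C3 ketone; the silyl ether and methyl ester are stable, and the weak acid should not enolise the ketone toward C4.

Step 13
Reactants: 21 methyl 3-[(1S,2S)-2-{[tert-butyl(diphenyl)silyl]oxymethyl}-1-methyl-3-oxocyclohexyl]propanoate
Product: 24 methyl 3-[(1R,6S)-6-{[tert-butyl(diphenyl)silyl]oxymethyl}-1-methyl-5-oxocyclohex-3-en-1-yl]propanoate, via lithium enolate 22 (not isolated), via silyl enol ether 23 (not isolated)
Conditions: LiN(iPr)2, THF, −78 °C; Me3SiCl; then Pd(OAc)2, MeCN, rt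
Reagents that add atoms: none
Why: Saegusa–Ito oxidation: kinetic deprotonation takes the unhindered C2 methylene rather than the C4 methine next to the quaternary carbon, and is faster than at the ester. Palladation of the silyl enol ether and β-hydride elimination give the C2=C1 enone; C4 is never enolised, so its configuration is kept.

Step 14
Reactants: 24 methyl 3-[(1R,6S)-6-{[tert-butyl(diphenyl)silyl]oxymethyl}-1-methyl-5-oxocyclohex-3-en-1-yl]propanoate; 25 potassium trifluoro(prop-1-en-2-yl)borate
Product: 26 methyl 3-[(1R,2S,5S)-2-{[tert-butyl(diphenyl)silyl]oxymethyl}-1-methyl-3-oxo-5-(prop-1-en-2-yl)cyclohexyl]propanoate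
Conditions: [Rh(cod)Cl]2 (cat.), (S)-BINAP, Et3N, dioxane/H2O, 70 °C
Reagents that add atoms: none
Why: Rhodium-catalysed asymmetric 1,4-addition of an alkenylboron reagent (Hayashi–Miyaura reaction): the alkenylrhodium species inserts the enone and water protonates the rhodium enolate. The new C1 stereocentre is set by the ligand: with (S)-BINAP the alkenyl group goes to the enone face from which the sequence carbonyl carbon, α carbon, β carbon runs clockwise, which in 24 is the face opposite the C5 methyl. Substrate bias is expected to be small because each face carries one syn-axial C5 substituent, so the catalyst should decide.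

Step 15
Reactants: 26 methyl 3-[(1R,2S,5S)-2-{[tert-butyl(diphenyl)silyl]oxymethyl}-1-methyl-3-oxo-5-(prop-1-en-2-yl)cyclohexyl]propanoate
Product: 28 methyl 3-[(1R,2S,5S)-2-{[tert-butyl(diphenyl)silyl]oxymethyl}-1-methyl-5-(prop-1-en-2-yl)-3-{[(trifluoromethyl)sulfonyl]oxy}cyclohex-3-en-1-yl]propanoate, via potassium enolate 27 (not isolated)
Conditions: KN(SiMe3)2, THF, −78 °C; then PhNTf2, −78 → 0 °C
Reagents that add atoms: N-phenylbis(trifluoromethanesulfonimide), O=S(=O)(N(c1ccccc1)S(=O)(=O)C(F)(F)F)C(F)(F)F
Why: Kinetic enol triflate formation: the bulky amide again takes the C2 methylene instead of the hindered C4 methine, and triflyl transfer to the enolate fixes the double bond at C2=C3. C1 and C4 are not touched.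

Step 16
Reactants: 28 alkenyl triflate
Product: 29 methyl 3-[(1R,2R,5S)-2-{[tert-butyl(diphenyl)silyl]oxymethyl}-1,3-dimethyl-5-(prop-1-en-2-yl)cyclohex-3-en-1-yl]propanoate
Conditions: MeZnCl, Pd(PPh3)4 (cat.), THF, 50 °C
Reagents that add atoms: methylzinc chloride, C[Zn]Cl
Why: Negishi coupling: oxidative addition of the alkenyl triflate to zerovalent palladium, transmetallation from zinc and reductive elimination put the methyl group on C3 without moving the alkene. The organozinc reagent does not attack the ester, and a methyl group has no β-hydrogen to lose.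

Step 17
Reactants: 29 methyl 3-[(1R,2R,5S)-2-{[tert-butyl(diphenyl)silyl]oxymethyl}-1,3-dimethyl-5-(prop-1-en-2-yl)cyclohex-3-en-1-yl]propanoate
Product: 30 methyl 3-[(1R,2R,5S)-2-(hydroxymethyl)-1,3-dimethyl-5-(prop-1-en-2-yl)cyclohex-3-en-1-yl]propanoate
Conditions: Bu4NF, AcOH, THF, rt
Reagents that add atoms: none
Why: Fluoride cleavage of the silyl ether; the acetic acid buffer keeps the alkoxide from closing the seven-membered lactone onto the ester and protects the skipped diene from base.

Step 18
Reactants: 30 methyl 3-[(1R,2R,5S)-2-(hydroxymethyl)-1,3-dimethyl-5-(prop-1-en-2-yl)cyclohex-3-en-1-yl]propanoate; 31 umbelliferone (7-hydroxy-2H-chromen-2-one)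
Product: 32 methyl 3-[(1R,2R,5S)-1,3-dimethyl-2-{[(2-oxo-2H-chromen-7-yl)oxy]methyl}-5-(prop-1-en-2-yl)cyclohex-3-en-1-yl]propanoate
Conditions: PPh3, DIAD, THF, 0 °C → rt
Reagents that add atoms: none
Why: Mitsunobu etherification: the phenol is acidic enough to be activated, and its anion displaces the alkoxyphosphonium group at the primary carbon C7, which is not a stereocentre. No base is present that could open the coumarin or isomerise the skipped diene.

Step 19
Reactants: 32 methyl ester of the target
Product: 34 3-[(1R,2R,5S)-1,3-dimethyl-2-{[(2-oxo-2H-chromen-7-yl)oxy]methyl}-5-(prop-1-en-2-yl)cyclohex-3-en-1-yl]propanoic acid, via lithium carboxylate 33 (not isolated)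
Conditions: LiOH, THF/H2O, 0 °C → rt; then 1 M HCl to pH 2
Reagents that add atoms: lithium hydroxide, [Li+].[OH-]
Why: Saponification of an unhindered methyl ester. If hydroxide also opens the coumarin lactone to the cis-coumarinate, acidification should close it again because the cis geometry is kept, so the intact target is expected after work-up.

## Compound list

1 | propanal | CCC=O | starting material
2 | (E)-N-tert-butylpropan-1-imine | CC/C=N/C(C)(C)C | intermediate
3 | 5-bromopent-1-ene | C=CCCCBr | starting material
4 | lithium aza-enolate of 2 (lithium tert-butyl(prop-1-enyl)amide) | CC=CN([Li])C(C)(C)C | intermediate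
5 | N-tert-butyl-2-methylhept-6-en-1-imine (racemic) | C=CCCCC(C)C=NC(C)(C)C | intermediate
6 | 2-methylhept-6-enal (racemic) | C=CCCCC(C)C=O | intermediate
7 | but-3-en-2-one (methyl vinyl ketone) | C=CC(C)=O | starting material
8 | 2-methyl-2-(3-oxobutyl)hept-6-enal (racemic) | C=CCCCC(C)(C=O)CCC(C)=O | intermediate
9 | 4-methyl-4-(pent-4-en-1-yl)cyclohex-2-en-1-one (racemic) | C=CCCCC1(C)C=CC(=O)CC1 | intermediate
10 | 4-methyl-4-(pent-4-en-1-yl)cyclohexa-2,5-dien-1-one | C=CCCCC1(C)C=CC(=O)C=C1 | intermediate
11 | 4-(4,5-dihydroxypentyl)-4-methylcyclohexa-2,5-dien-1-one | OCC(O)CCCC1(C)C=CC(=O)C=C1 | intermediate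
12 | 4-(1-methyl-4-oxocyclohexa-2,5-dien-1-yl)butanal | CC1(CCCC=O)C=CC(=O)C=C1 | intermediate
13 | (4aS,8aR)-4a-methyl-3,4,4a,8a-tetrahydronaphthalene-1,7(2H,8H)-dione (cis-fused) | O=C1CCC[C@@]2(C)C=CC(=O)C[C@@H]12 | intermediate
14 | (4a'S,8a'R)-4a'-methyl-3',4',4a',8a'-tetrahydro-2'H-spiro[1,3-dioxolane-2,1'-naphthalen]-7'(8'H)-one (C3 ethylene ketal of 13) | O1CCOC12CCC[C@@]3(C)C=CC(=O)C[C@@H]23 | intermediate
15 | potassium dienolate of 14 (C7=C8–OK) | O1CCOC12CCC[C@@]3(C)C=CC(O[K])=C[C@@H]23 | intermediate
16 | 8'-hydroxy derivative of 14 (both epimers at C7) | O1CCOC12CCC[C@@]3(C)C=CC(=O)C(O)[C@@H]23 | intermediate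
17 | 5',6'-dihydro derivative of 16 (saturated α-ketol, both epimers at C7) | O1CCOC12CCC[C@@]3(C)CCC(=O)C(O)[C@@H]23 | intermediate
18 | methyl 3-[(6S,7S)-6-formyl-7-methyl-1,4-dioxaspiro[4.5]decan-7-yl]propanoate | O1CCOC12CCC[C@@](C)(CCC(=O)OC)[C@H]2C=O | intermediate
19 | methyl 3-[(6S,7S)-6-(hydroxymethyl)-7-methyl-1,4-dioxaspiro[4.5]decan-7-yl]propanoate | O1CCOC12CCC[C@@](C)(CCC(=O)OC)[C@H]2CO | intermediate
20 | methyl 3-[(6S,7S)-6-{[tert-butyl(diphenyl)silyl]oxymethyl}-7-methyl-1,4-dioxaspiro[4.5]decan-7-yl]propanoate | O1CCOC12CCC[C@@](C)(CCC(=O)OC)[C@H]2CO[Si](c1ccccc1)(c1ccccc1)C(C)(C)C | intermediate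
21 | methyl 3-[(1S,2S)-2-{[tert-butyl(diphenyl)silyl]oxymethyl}-1-methyl-3-oxocyclohexyl]propanoate | O=C1CCC[C@@](C)(CCC(=O)OC)[C@H]1CO[Si](c1ccccc1)(c1ccccc1)C(C)(C)C | intermediate
22 | lithium enolate of 21 (C2=C3–OLi) | [Li]OC1=CCC[C@@](C)(CCC(=O)OC)[C@H]1CO[Si](c1ccccc1)(c1ccccc1)C(C)(C)C | intermediate
23 | trimethylsilyl enol ether of 21 (C2=C3–OSiMe3) | C[Si](C)(C)OC1=CCC[C@@](C)(CCC(=O)OC)[C@H]1CO[Si](c1ccccc1)(c1ccccc1)C(C)(C)C | intermediate
24 | methyl 3-[(1R,6S)-6-{[tert-butyl(diphenyl)silyl]oxymethyl}-1-methyl-5-oxocyclohex-3-en-1-yl]propanoate | O=C1C=CC[C@@](C)(CCC(=O)OC)[C@H]1CO[Si](c1ccccc1)(c1ccccc1)C(C)(C)C | intermediate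
25 | potassium trifluoro(prop-1-en-2-yl)borate | [K+].C=C(C)[B-](F)(F)F | starting material
26 | methyl 3-[(1R,2S,5S)-2-{[tert-butyl(diphenyl)silyl]oxymethyl}-1-methyl-3-oxo-5-(prop-1-en-2-yl)cyclohexyl]propanoate | O=C1C[C@@H](C(C)=C)C[C@@](C)(CCC(=O)OC)[C@H]1CO[Si](c1ccccc1)(c1ccccc1)C(C)(C)C | intermediate
27 | potassium enolate of 26 (C2=C3–OK) | [K]OC1=C[C@@H](C(C)=C)C[C@@](C)(CCC(=O)OC)[C@H]1CO[Si](c1ccccc1)(c1ccccc1)C(C)(C)C | intermediate
28 | methyl 3-[(1R,2S,5S)-2-{[tert-butyl(diphenyl)silyl]oxymethyl}-1-methyl-5-(prop-1-en-2-yl)-3-{[(trifluoromethyl)sulfonyl]oxy}cyclohex-3-en-1-yl]propanoate | FC(F)(F)S(=O)(=O)OC1=C[C@@H](C(C)=C)C[C@@](C)(CCC(=O)OC)[C@H]1CO[Si](c1ccccc1)(c1ccccc1)C(C)(C)C | intermediate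
29 | methyl 3-[(1R,2R,5S)-2-{[tert-butyl(diphenyl)silyl]oxymethyl}-1,3-dimethyl-5-(prop-1-en-2-yl)cyclohex-3-en-1-yl]propanoate | CC1=C[C@@H](C(C)=C)C[C@@](C)(CCC(=O)OC)[C@H]1CO[Si](c1ccccc1)(c1ccccc1)C(C)(C)C | intermediate
30 | methyl 3-[(1R,2R,5S)-2-(hydroxymethyl)-1,3-dimethyl-5-(prop-1-en-2-yl)cyclohex-3-en-1-yl]propanoate | CC1=C[C@@H](C(C)=C)C[C@@](C)(CCC(=O)OC)[C@H]1CO | intermediate
31 | umbelliferone (7-hydroxy-2H-chromen-2-one) | O=c1ccc2ccc(O)cc2o1 | starting material
32 | methyl 3-[(1R,2R,5S)-1,3-dimethyl-2-{[(2-oxo-2H-chromen-7-yl)oxy]methyl}-5-(prop-1-en-2-yl)cyclohex-3-en-1-yl]propanoate | CC1=C[C@@H](C(C)=C)C[C@@](C)(CCC(=O)OC)[C@H]1COc1ccc2ccc(=O)oc2c1 | intermediate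
33 | lithium salt of 34 | CC1=C[C@@H](C(C)=C)C[C@@](C)(CCC(=O)[O-])[C@H]1COc1ccc2ccc(=O)oc2c1.[Li+] | intermediate
34 | 3-[(1R,2R,5S)-1,3-dimethyl-2-{[(2-oxo-2H-chromen-7-yl)oxy]methyl}-5-(prop-1-en-2-yl)cyclohex-3-en-1-yl]propanoic acid | C=C(C)[C@@H]1C=C(C)[C@H](COc2ccc3ccc(=O)oc3c2)[C@](C)(CCC(=O)O)C1 | target

## Step count and least certain steps

Total step count: 19. Longest linear sequence: 19 steps (1 to 34); 3, 7, 25 and 31 are bought and enter along this one line.

**Step 6 (key step).** The six-membered closure of an aliphatic enaminol is slower than the five-membered closures for which this catalysis is best known. Dimerisation of the aldehyde, aldol condensation or base-induced Michael addition of the aldehyde α carbon may therefore compete, discrimination between the two enone arms may be incomplete, and base may epimerise C4 of 13 toward the trans-fused isomer. The fallback keeps the same bond and the same polarity reversal at C3 but uses a nitronate; it sets out from 12 and comes back at 13. The aldehyde of 12 would be reduced selectively (NaBH4, EtOH/CH2Cl2, −78 °C) to 4-(4-hydroxybutyl)-4-methylcyclohexa-2,5-dien-1-one F1. This would be converted (I2, PPh3, imidazole) into 4-(4-iodobutyl)-4-methylcyclohexa-2,5-dien-1-one F2 and then (NaNO2, DMF, Kornblum substitution) into 4-methyl-4-(4-nitrobutyl)cyclohexa-2,5-dien-1-one F3. A bifunctional cinchona-derived amine–thiourea catalyst would close C3–C4 by intramolecular Michael addition of the nitronate to one enantiotopic enone arm, giving cis-fused 4a-methyl-8-nitro-4a,5,6,7,8,8a-hexahydronaphthalen-2(1H)-one F4. A Nef reaction (NaNO2, AcOH, DMSO, 35 °C) would turn the secondary nitro group into the C3 carbonyl of 13.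

**Step 14.** Insertion may be slow because of the quaternary C5, so that protodeboronation of 25 wins; facial selectivity may be poor if the substrate's own bias opposes the ligand; and the warm amine medium may epimerise C4. The fallback changes from a catalytic, ligand-controlled addition to a stoichiometric organocopper addition with enolate capture; it sets out from 24 and comes back at 28, passing 26 by. Addition of (CH2=CMe)2CuLi (from 2-bromopropene, tBuLi and CuBr·SMe2) with Me3SiCl in THF at −78 °C would give methyl 3-[(1R,2S,5S)-2-{[tert-butyl(diphenyl)silyl]oxymethyl}-1-methyl-5-(prop-1-en-2-yl)-3-[(trimethylsilyl)oxy]cyclohex-3-en-1-yl]propanoate F5. Treatment with CsF and PhNTf2 in DME would convert it into 28. This fallback gives up ligand control, so the C1 epimers would have to be separated at 28 or 29.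

**Step 7.** Ketalisation may also take the enone carbonyl, or the acid may epimerise C4. The fallback protects both carbonyls and releases one; it sets out from 13 and comes back at 14. Exhaustive ketalisation (ethylene glycol, TsOH, toluene, Dean–Stark) would give the bis(ethylene ketal) of 13, F6. Selective hydrolysis of the allylic ketal, which ionises faster than the saturated one (PPTS, wet acetone, rt), would then give 14.

**Step 4.** Quinone dehydrogenation of 4,4-dialkylcyclohexenones can stall, and acid formed in the reaction can trigger a dienone–phenol shift. The fallback goes through a selenide; it sets out from 9 and comes back at 10. Kinetic deprotonation (LiN(iPr)2, THF, −78 °C), which can only occur at C6 of the enone, and capture with PhSeCl would give 4-methyl-4-(pent-4-en-1-yl)-6-(phenylselanyl)cyclohex-2-en-1-one F7. Oxidation (H2O2, pyridine, CH2Cl2, 0 °C) and syn elimination of the selenoxide would give 10.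

**Step 18.** Displacement at C7 is slowed by the branched C4 and the neighbouring quaternary C5, so alkylation of the reduced azodicarboxylate or elimination toward the ring may compete. The fallback replaces the redox condensation by a two-step alkylation; it sets out from 30 and comes back at 32. Tf2O and 2,6-lutidine in CH2Cl2 at −78 °C would give methyl 3-[(1R,2R,5S)-1,3-dimethyl-5-(prop-1-en-2-yl)-2-({[(trifluoromethyl)sulfonyl]oxy}methyl)cyclohex-3-en-1-yl]propanoate F8. The potassium salt of 31 (K2CO3, MeCN, 0 °C) would displace the triflate to give 32.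

## Further compounds

F1 | step 6 | 4-(4-hydroxybutyl)-4-methylcyclohexa-2,5-dien-1-one | CC1(CCCCO)C=CC(=O)C=C1
F2 | step 6 | 4-(4-iodobutyl)-4-methylcyclohexa-2,5-dien-1-one | CC1(CCCCI)C=CC(=O)C=C1
F3 | step 6 | 4-methyl-4-(4-nitrobutyl)cyclohexa-2,5-dien-1-one | CC1(CCCC[N+](=O)[O-])C=CC(=O)C=C1
F4 | step 6 | cis-fused 4a-methyl-8-nitro-4a,5,6,7,8,8a-hexahydronaphthalen-2(1H)-one (ring fusion as in 13; both epimers at the nitro-bearing carbon) | [O-][N+](=O)C1CCC[C@@]2(C)C=CC(=O)C[C@@H]12
F5 | step 14 | methyl 3-[(1R,2S,5S)-2-{[tert-butyl(diphenyl)silyl]oxymethyl}-1-methyl-5-(prop-1-en-2-yl)-3-[(trimethylsilyl)oxy]cyclohex-3-en-1-yl]propanoate | C[Si](C)(C)OC1=C[C@@H](C(C)=C)C[C@@](C)(CCC(=O)OC)[C@H]1CO[Si](c1ccccc1)(c1ccccc1)C(C)(C)C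
F6 | step 7 | bis(ethylene ketal) of 13 | O1CCOC12CCC[C@@]3(C)C=CC4(OCCO4)C[C@@H]23
F7 | step 4 | 4-methyl-4-(pent-4-en-1-yl)-6-(phenylselanyl)cyclohex-2-en-1-one (racemic, both diastereomers) | C=CCCCC1(C)C=CC(=O)C([Se]c2ccccc2)C1
F8 | step 18 | methyl 3-[(1R,2R,5S)-1,3-dimethyl-5-(prop-1-en-2-yl)-2-({[(trifluoromethyl)sulfonyl]oxy}methyl)cyclohex-3-en-1-yl]propanoate | CC1=C[C@@H](C(C)=C)C[C@@](C)(CCC(=O)OC)[C@H]1COS(=O)(=O)C(F)(F)F
A1 | alternative 1 | 2-{[tert-butyl(dimethyl)silyl]oxymethyl}-6-hydroxy-1,6-dimethylbicyclo[3.2.1]octan-3-one (both epimers at the carbinol carbon) | CC1(O)C[C@]2(C)C[C@H]1CC(=O)[C@@H]2CO[Si](C)(C)C(C)(C)C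
A2 | alternative 2 | 2-methylcyclohexan-1-one | CC1CCCCC1=O
A3 | alternative 2 | pent-1-en-3-one | CCC(=O)C=C
A4 | alternative 2 | (R)-1,4a-dimethyl-4,4a,5,6,7,8-hexahydronaphthalen-2(3H)-one | CC1=C2CCCC[C@]2(C)CCC1=O
A5 | alternative 3 | 2,6-dimethylbenzoic acid | Cc1cccc(C)c1C(=O)O
A6 | alternative 3 | (2,6-dimethylcyclohexa-2,5-dien-1-yl)methyl diazoacetate | CC1=CCC=C(C)C1COC(=O)C=[N+]=[N-]
A7 | alternative 3 | cyclopropane-fused tricyclic δ-lactone (carbenoid carbon bridging C5 and C6, lactone spanning C5 and C4) | CC1=CC[C@H]2[C@H]3C(=O)OC[C@@H]1[C@@]23C
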